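**Retrosynthetic overview**

1. Target 32 ⇐ singlet-oxygen ene reaction of angelate 30 ⇐ C3 acylation of diol 26 ⇐ acetone aldol condensation at C7 and PMB removal from 8-ketone 21.
2. 21 ⇐ octalin 16 by alkene hydrogenation, Baeyer–Villiger oxidation of the C4 acetyl group (C4–C becomes C4–O with retention), deacetylation and C8 oxidation.
3. 16 ⇐ acyclic trienone 15 by an intramolecular Diels–Alder reaction that makes C3–C4 and C5–C10 and closes ring A and ring B together; no ring exists before this step.
4. Enabling feature: in ring A (C1, C2, C3, C4, C5, C10) the oxygen on C3 and the tertiary carbinol C4 (a masked acetyl-bearing carbon) let C3–C2–C1–C10 act as a 1-alkoxydiene and C4=C5 as an α-methyl enone, polarity-matched. The C6–C9 chain of ring B is the tether between C5 and C10, and its C8 oxygen (the later ketone) is a temporary stereocentre that sets the absolute configuration.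
5. 15 ⇐ (R)-2-(but-3-en-1-yl)oxirane 1 by acetylide opening, carboalumination–iodination, acetylation, cross metathesis, Heck vinylation with a vinylboronate and copper-mediated etherification.

Key step: step 7

Remark: positions are numbered as in eudesmane (ring A = C1, C2, C3, C4, C5, C10; ring B = C5–C10; methyls on C4 and C10; C11 with two methyls on C7; β = face of the C10 methyl, α = face of H-5). Epoxide 1 is taken as a commercial compound.

**Route**

Step 1
Reactants: 1 (R)-2-(but-3-en-1-yl)oxirane; 2 lithium acetylide–ethylenediamine complex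
Product: 3 (R)-oct-1-en-7-yn-5-ol
Conditions: LiC≡CH·H2NCH2CH2NH2, DMSO, 0 °C → rt; aq. NH4Cl
Reagents that add atoms: lithium acetylide–ethylenediamine complex, [Li+].[C-]#C.NCCN
Why: SN2 opening of the terminal epoxide at its CH2 carbon by the acetylide should leave the carbinol stereocentre (the later C8) untouched.

Step 2
Reactants: 3 (R)-oct-1-en-7-yn-5-ol; 4 trimethylaluminium; 5 iodine
Product: 7 (1E,4R)-1-iodo-2-methylocta-1,7-dien-4-ol, via alkenylalane 6 (not isolated)
Conditions: AlMe3 (3 equiv), Cp2ZrCl2 (25 mol %), CH2Cl2, 0 °C → rt; then I2, THF, −30 → 0 °C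
Reagents that add atoms: trimethylaluminium, C[Al](C)C; iodine, II
Why: Zirconium-catalysed syn-carboalumination of the terminal alkyne (Negishi) puts methyl on the internal carbon and aluminium on the terminus, and iodinolysis with retention should give the (E)-iodoalkene with the chain trans to iodine; the terminal alkene is inert here.

Step 3
Reactants: 7 (1E,4R)-1-iodo-2-methylocta-1,7-dien-4-ol; 8 acetic anhydride
Product: 9 (1E,4R)-1-iodo-2-methylocta-1,7-dien-4-yl acetate
Conditions: Ac2O, pyridine, DMAP (cat.), CH2Cl2, 0 °C → rt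
Reagents that add atoms: acetic anhydride, CC(=O)OC(C)=O
Why: Standard O-acetylation; the acetate blocks oxa-Michael addition onto the later enone and becomes the equatorial control element of the key step.

Step 4
Reactants: 9 (1E,4R)-1-iodo-2-methylocta-1,7-dien-4-yl acetate; 10 3-methylbut-3-en-2-one
Product: 11 (3E,7R,9E)-10-iodo-3,9-dimethyl-2-oxodeca-3,9-dien-7-yl acetate
Conditions: second-generation Hoveyda–Grubbs catalyst RuCl2(H2IMes)(=CH-C6H4-2-OiPr) (5 mol %), 10 (8 equiv), CH2Cl2, 40 °C
Reagents that add atoms: 3-methylbut-3-en-2-one, CC(=O)C(C)=C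
Why: Olefin cross metathesis of a terminal alkene with a 1,1-disubstituted enone partner should give the thermodynamically preferred (E)-trisubstituted enone, and the trisubstituted iodoalkene does not engage the ruthenium carbene.

Step 5
Reactants: 11 (3E,7R,9E)-10-iodo-3,9-dimethyl-2-oxodeca-3,9-dien-7-yl acetate; 12 4,4,5,5-tetramethyl-2-vinyl-1,3,2-dioxaborolane
Product: 13 (3E,7R,9E,11E)-3,9-dimethyl-2-oxo-12-(4,4,5,5-tetramethyl-1,3,2-dioxaborolan-2-yl)dodeca-3,9,11-trien-7-yl acetate
Conditions: Pd(OAc)2 (5 mol %), P(o-tol)3 (10 mol %), AgOAc (1.2 equiv), MeCN, 50 °C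
Reagents that add atoms: 4,4,5,5-tetramethyl-2-vinyl-1,3,2-dioxaborolane, C=CB1OC(C)(C)C(C)(C)O1
Why: Heck–Mizoroki vinylation of the alkenyl iodide with the vinylboronate (boron retained) should give the new (E)-alkene by syn-insertion and syn-β-hydride elimination while the trisubstituted alkene keeps its geometry; the silver salt suppresses the Suzuki pathway.

Step 6
Reactants: 13 dienylboronate; 14 4-methoxybenzyl alcohol
Product: 15 (3E,7R,9E,11E)-12-[(4-methoxybenzyl)oxy]-3,9-dimethyl-2-oxododeca-3,9,11-trien-7-yl acetate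
Conditions: Cu(OAc)2 (2 equiv), Et3N (4 equiv), 14 (5 equiv), 3-hexyne (additive), 4 Å MS, CH2Cl2, air, rt
Reagents that add atoms: 4-methoxybenzyl alcohol, COc1ccc(CO)cc1
Why: Chan–Lam–Evans oxidative C–O coupling of an alkenylboronate with an alcohol under divalent copper proceeds with retention of alkene geometry and should give the (1E,3E)-1-alkoxydiene under basic conditions that spare the enol ether.

Step 7
Reactants: 15 acyclic trienone
Product: 16 trans-fused Δ1-octalin with 3α-(4-methoxybenzyloxy), 4α-acetyl, 4β-methyl, 5α-H, 8α-acetoxy and 10β-methyl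
Conditions: toluene (0.01 M), BHT (5 mol %), base-washed sealed tube, 120 °C
Reagents that add atoms: none
Why: Concerted, asynchronous intramolecular [4+2] cycloaddition of a 1-alkoxy-1,3-diene with a tethered enone, a well-known reaction class; the donor-substituted diene (largest HOMO coefficient at C10) and the acetyl-activated dienophile (largest LUMO coefficient at C5) are polarity-matched, so C5–C10 bonding leads and C3–C4 follows. Ring A closes as the cyclohexene of the [4+2] event (C10=C1–C2=C3 plus C4=C5), and ring B closes at the same time in the fused mode through the four-carbon tether C6–C9 that joins diene terminus C10 to dienophile carbon C5 in a chair-like array. C3 and C10 follow from the (E,E)-diene geometry (O–C3 and C9–C10 end on one face), C4 and C5 from the (E)-enone geometry (acetyl cis to H-5, C4 methyl cis to C6), and the C3/C4 and C10/C5 relationships from the endo orientation of the acetyl group, which is the same transition state that gives the trans ring fusion. The absolute sense is set by the C8 acetoxy group, which should sit equatorial on the chair-like tether to avoid a syn-diaxial contact with the C10 methyl. The step needs endo (trans-fused) over exo (cis-fused) selectivity and one diene face; the first rests on the carbonyl endo preference reinforced by the tether chair, the second on the C8 stereocentre. Regiochemistry is fixed by the tether.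

Step 8
Reactants: 16 Δ1-octalin
Product: 17 trans-decalin with 3α-(4-methoxybenzyloxy), 4α-acetyl, 4β-methyl, 8α-acetoxy and 10β-methyl
Conditions: H2 (1 atm), [Ir(cod)(PCy3)(py)]PF6 (5 mol %), CH2Cl2, rt
Reagents that add atoms: none
Why: Homogeneous hydrogenation with a catalyst that accepts hindered ring alkenes should saturate C1=C2 without hydrogenolysis of the PMB ether or reduction of the ketone; no stereocentre is formed.

Step 9
Reactants: 17 methyl ketone; 18 3-chloroperoxybenzoic acid
Product: 19 4α,8α-diacetoxy-3α-(4-methoxybenzyloxy)-4β,10β-dimethyl-trans-decalin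
Conditions: mCPBA (3 equiv), Na2HPO4, CH2Cl2, rt → 40 °C
Reagents that add atoms: 3-chloroperoxybenzoic acid, OOC(=O)c1cccc(Cl)c1
Why: Baeyer–Villiger oxidation in which the tertiary C4 migrates in preference to methyl with retention of configuration should turn the 4α-acetyl group into the 4α-acetate.

Step 10
Reactants: 19 diacetate
Product: 20 4α,8α-dihydroxy-3α-(4-methoxybenzyloxy)-4β,10β-dimethyl-trans-decalin
Conditions: LiAlH4, THF, 0 °C; aqueous work-up
Reagents that add atoms: none
Why: Hydride reduction should cleave both acetates, the hindered tertiary one included, and leave the PMB ether and all stereocentres untouched.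

Step 11
Reactants: 20 diol
Product: 21 4α-hydroxy-3α-(4-methoxybenzyloxy)-4β,10β-dimethyl-trans-decalin-8-one
Conditions: Dess–Martin periodinane, NaHCO3, CH2Cl2, 0 °C → rt
Reagents that add atoms: none
Why: Only the secondary C8 alcohol can be oxidised (C4–OH is tertiary), which removes the temporary stereocentre.

Step 12
Reactants: 21 hydroxy ketone; 22 acetone
Product: 24 4α,11-dihydroxy-3α-(4-methoxybenzyloxy)eudesman-8-one (C7 epimers), via lithium enolate 23 (not isolated)
Conditions: LiN(iPr)2 (2.5 equiv), THF, −78 °C; then acetone (5 equiv), −78 °C; AcOH quench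
Reagents that add atoms: acetone, CC(C)=O
Why: After alkoxide formation at C4, kinetic deprotonation should occur at C7 (C9 is neopentylic beside quaternary C10), and the aldol addition to acetone gives the β-hydroxy ketone; the C7 configuration is removed in the next step.

Step 13
Reactants: 24 aldol adduct
Product: 25 4α-hydroxy-3α-(4-methoxybenzyloxy)eudesm-7(11)-en-8-one
Conditions: TsOH·H2O (10 mol %), benzene, 50 °C
Reagents that add atoms: none
Why: Acid-catalysed dehydration of the tertiary β-hydroxy ketone through its enol should give the conjugated tetrasubstituted enone, while the isolated C4 carbinol (deactivated by the adjacent C3 oxygen) ionises more slowly.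

Step 14
Reactants: 25 PMB ether
Product: 26 3α,4α-dihydroxyeudesm-7(11)-en-8-one
Conditions: DDQ (1.5 equiv), CH2Cl2/pH 7 buffer (10:1), 0 °C → rt
Reagents that add atoms: none
Why: Oxidative cleavage of the 4-methoxybenzyl ether by benzylic hydride abstraction and hydrolysis should spare the enone and the tertiary alcohol.

Step 15
Reactants: 26 diol; 27 angelic acid; 28 2,4,6-trichlorobenzoyl chloride
Product: 30 3α-angeloyloxy-4α-hydroxyeudesm-7(11)-en-8-one, via mixed anhydride 29 (not isolated)
Conditions: 27, 28, Et3N, toluene, rt; then 26, toluene, 80 °C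
Reagents that add atoms: angelic acid, C/C=C(/C)C(=O)O
Why: Yamaguchi-type esterification through the mixed anhydride, run without a nucleophilic catalyst, should acylate the secondary C3 hydroxyl (the tertiary C4 hydroxyl does not react) and keep the (Z)-geometry of the acyl group.

Step 16
Reactants: 30 angelate; 31 dioxygen
Product: 32 3α-angeloyloxy-4α-hydroxy-11-hydroperoxyeudesm-6-en-8-one (CNP0161122.2)
Conditions: O2, tetraphenylporphyrin (cat.), visible light, CH2Cl2, −20 °C
Reagents that add atoms: dioxygen, O=O
Why: Schenck ene reaction of singlet oxygen with the s-cis-locked tetrasubstituted enone should follow the geminal rule (oxygen to C11, hydrogen taken from C6) to give the C6=C7 enone and the tertiary hydroperoxide; the less electron-rich trisubstituted angelate should react more slowly, and C11 is not stereogenic.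

**Compound list**

1 | (R)-2-(but-3-en-1-yl)oxirane | C=CCC[C@@H]1CO1 | starting material
2 | lithium acetylide–ethylenediamine complex | [Li+].[C-]#C.NCCN | starting material
3 | (R)-oct-1-en-7-yn-5-ol | C=CCC[C@@H](O)CC#C | intermediate
4 | trimethylaluminium | C[Al](C)C | starting material
5 | iodine | II | starting material
6 | dimethyl[(1E,4R)-4-(dimethylalumanyloxy)-2-methylocta-1,7-dien-1-yl]alumane | C=CCC[C@@H](O[Al](C)C)C/C(C)=C/[Al](C)C | intermediate
7 | (1E,4R)-1-iodo-2-methylocta-1,7-dien-4-ol | C=CCC[C@@H](O)C/C(C)=C/I | intermediate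
8 | acetic anhydride | CC(=O)OC(C)=O | starting material
9 | (1E,4R)-1-iodo-2-methylocta-1,7-dien-4-yl acetate | C=CCC[C@@H](OC(C)=O)C/C(C)=C/I | intermediate
10 | 3-methylbut-3-en-2-one | CC(=O)C(C)=C | starting material
11 | (3E,7R,9E)-10-iodo-3,9-dimethyl-2-oxodeca-3,9-dien-7-yl acetate | CC(=O)/C(C)=C/CC[C@@H](OC(C)=O)C/C(C)=C/I | intermediate
12 | 4,4,5,5-tetramethyl-2-vinyl-1,3,2-dioxaborolane | C=CB1OC(C)(C)C(C)(C)O1 | starting material
13 | (3E,7R,9E,11E)-3,9-dimethyl-2-oxo-12-(4,4,5,5-tetramethyl-1,3,2-dioxaborolan-2-yl)dodeca-3,9,11-trien-7-yl acetate | CC(=O)/C(C)=C/CC[C@@H](OC(C)=O)C/C(C)=C/C=C/B1OC(C)(C)C(C)(C)O1 | intermediate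
14 | 4-methoxybenzyl alcohol | COc1ccc(CO)cc1 | starting material
15 | (3E,7R,9E,11E)-12-[(4-methoxybenzyl)oxy]-3,9-dimethyl-2-oxododeca-3,9,11-trien-7-yl acetate | CC(=O)/C(C)=C/CC[C@@H](OC(C)=O)C/C(C)=C/C=C/OCc1ccc(OC)cc1 | intermediate
16 | trans-fused Δ1-octalin: 3α-(4-methoxybenzyloxy), 4α-acetyl, 4β-methyl, 5α-H, 8α-acetoxy, 10β-methyl | COc1ccc(CO[C@@H]2C=C[C@]3(C)C[C@H](OC(C)=O)CC[C@H]3[C@]2(C)C(C)=O)cc1 | intermediate
17 | 1,2-dihydro derivative of 16 (trans-decalin) | COc1ccc(CO[C@@H]2CC[C@]3(C)C[C@H](OC(C)=O)CC[C@H]3[C@]2(C)C(C)=O)cc1 | intermediate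
18 | 3-chloroperoxybenzoic acid | OOC(=O)c1cccc(Cl)c1 | starting material
19 | 4α,8α-diacetoxy-3α-(4-methoxybenzyloxy)-4β,10β-dimethyl-trans-decalin | COc1ccc(CO[C@@H]2CC[C@]3(C)C[C@H](OC(C)=O)CC[C@H]3[C@]2(C)OC(C)=O)cc1 | intermediate
20 | 4α,8α-dihydroxy-3α-(4-methoxybenzyloxy)-4β,10β-dimethyl-trans-decalin | COc1ccc(CO[C@@H]2CC[C@]3(C)C[C@H](O)CC[C@H]3[C@]2(C)O)cc1 | intermediate
21 | 4α-hydroxy-3α-(4-methoxybenzyloxy)-4β,10β-dimethyl-trans-decalin-8-one | COc1ccc(CO[C@@H]2CC[C@]3(C)CC(=O)CC[C@H]3[C@]2(C)O)cc1 | intermediate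
22 | acetone | CC(C)=O | starting material
23 | dilithium C4-alkoxide C7(8)-enolate of 21 | COc1ccc(CO[C@@H]2CC[C@]3(C)CC(O[Li])=CC[C@H]3[C@]2(C)O[Li])cc1 | intermediate
24 | 4α,11-dihydroxy-3α-(4-methoxybenzyloxy)eudesman-8-one (C7 not defined) | COc1ccc(CO[C@@H]2CC[C@]3(C)CC(=O)C(C(C)(C)O)C[C@H]3[C@]2(C)O)cc1 | intermediate
25 | 4α-hydroxy-3α-(4-methoxybenzyloxy)eudesm-7(11)-en-8-one | COc1ccc(CO[C@@H]2CC[C@]3(C)CC(=O)C(=C(C)C)C[C@H]3[C@]2(C)O)cc1 | intermediate
26 | 3α,4α-dihydroxyeudesm-7(11)-en-8-one | O[C@@H]1CC[C@]2(C)CC(=O)C(=C(C)C)C[C@H]2[C@]1(C)O | intermediate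
27 | angelic acid, (Z)-2-methylbut-2-enoic acid | C/C=C(/C)C(=O)O | starting material
28 | 2,4,6-trichlorobenzoyl chloride | O=C(Cl)c1c(Cl)cc(Cl)cc1Cl | starting material
29 | angelic 2,4,6-trichlorobenzoic anhydride | C/C=C(/C)C(=O)OC(=O)c1c(Cl)cc(Cl)cc1Cl | intermediate
30 | 3α-angeloyloxy-4α-hydroxyeudesm-7(11)-en-8-one | C/C=C(/C)C(=O)O[C@@H]1CC[C@]2(C)CC(=O)C(=C(C)C)C[C@H]2[C@]1(C)O | intermediate
31 | dioxygen | O=O | starting material
32 | 3α-angeloyloxy-4α-hydroxy-11-hydroperoxyeudesm-6-en-8-one (CNP0161122.2) | C/C=C(/C)C(=O)O[C@@H]1CC[C@]2(C)CC(=O)C(C(C)(C)OO)=C[C@H]2[C@]1(C)O | target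

**Step count and risks**

Total step count: 16. Longest linear sequence: 16 steps (1 → 32).

Steps most likely to fail:

1. Step 7. The cycloaddition may pass through the exo transition state to a competing extent (cis-fused octalin), and the acid-labile dienyl ether may hydrolyse or isomerise at the temperature required before the rings close. Fallback: change the diene substituent from oxygen to boron so that Lewis-acid promotion becomes possible. Setting out from 13, Et2AlCl (1.1 equiv, CH2Cl2, −40 → 0 °C) should drive the intramolecular Diels–Alder reaction of the 1-boryl diene through the endo transition state to the allylboronate cycloadduct F1. NaBO3·4H2O (THF/H2O, 0 °C) should then oxidise the C3–B bond with retention to the allylic alcohol F2. 4-Methoxybenzyl 2,2,2-trichloroacetimidate with La(OTf)3 (cat., toluene) should give 16, where the route is rejoined.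

2. Step 6. Protodeboronation and oxidative homocoupling of the dienylboronate may outrun C–O bond formation, and the enol ether may be lost by hydrolysis during copper removal. Fallback: make the C1–C2 bond last, with the oxygen already on the two-carbon partner. Setting out from 14, KH and trichloroethylene (THF) should give 4-methoxybenzyl (E)-1,2-dichlorovinyl ether F3. n-BuLi (2.2 equiv, −78 °C) then MeOH should give 4-methoxybenzyl ethynyl ether F4, which is kept cold. Pinacolborane with Cp2ZrHCl (cat.) should give the (E)-2-alkoxyvinylboronate F5 by syn-hydroboration. Suzuki–Miyaura coupling of F5 with iodide 11 (Pd(dppf)Cl2, K3PO4, THF/H2O, rt) should give 15, where the route is rejoined.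

3. Step 16. Ene oxygenation of the angelate double bond and secondary reactions of the allylic hydroperoxide may set in before 30 is consumed. Fallback: oxygenate before the angelate is present. Setting out from 26, the same photooxygenation should give the hydroperoxy diol F6. TBSCl and imidazole (DMF, 0 °C) should silylate the more acidic hydroperoxide to the silyl peroxide F7. Acylation of the C3 hydroxyl with mixed anhydride 29 (toluene, 80 °C) should give the angelate F8. HF·pyridine (THF, 0 °C) should then release 32.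

Further compounds
F1 | step 7 | trans-fused Δ1-octalin with 3α-(pinacolboryl), 4α-acetyl, 4β-methyl, 8α-acetoxy, 10β-methyl | CC1(C)OB(OC1(C)C)[C@@H]2C=C[C@]3(C)C[C@H](OC(C)=O)CC[C@H]3[C@]2(C)C(C)=O
F2 | step 7 | trans-fused Δ1-octalin with 3α-hydroxy, 4α-acetyl, 4β-methyl, 8α-acetoxy, 10β-methyl | O[C@@H]1C=C[C@]2(C)C[C@H](OC(C)=O)CC[C@H]2[C@]1(C)C(C)=O
F3 | step 6 | 4-methoxybenzyl (E)-1,2-dichlorovinyl ether | COc1ccc(CO/C(Cl)=C\Cl)cc1
F4 | step 6 | 4-methoxybenzyl ethynyl ether | COc1ccc(COC#C)cc1
F5 | step 6 | (E)-2-[2-(4-methoxybenzyloxy)vinyl]-4,4,5,5-tetramethyl-1,3,2-dioxaborolane | COc1ccc(CO/C=C/B2OC(C)(C)C(C)(C)O2)cc1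
F6 | step 16 | 3α,4α-dihydroxy-11-hydroperoxyeudesm-6-en-8-one | O[C@@H]1CC[C@]2(C)CC(=O)C(C(C)(C)OO)=C[C@H]2[C@]1(C)O
F7 | step 16 | 11-(tert-butyldimethylsilylperoxy)-3α,4α-dihydroxyeudesm-6-en-8-one | O[C@@H]1CC[C@]2(C)CC(=O)C(C(C)(C)OO[Si](C)(C)C(C)(C)C)=C[C@H]2[C@]1(C)O
F8 | step 16 | 3α-angeloyloxy-11-(tert-butyldimethylsilylperoxy)-4α-hydroxyeudesm-6-en-8-one | C/C=C(/C)C(=O)O[C@@H]1CC[C@]2(C)CC(=O)C(C(C)(C)OO[Si](C)(C)C(C)(C)C)=C[C@H]2[C@]1(C)O
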